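**Strategy.** Everything rests on cutting C4=C5 of the cyclohexadienone ring (benzofuran numbering of the target throughout). The precursor is a cis-2-aryl-3-methyl tetrahydrofuran whose quaternary C3a carries the allyl group, a non-enolisable aldehyde (C4) and the exocyclic vinylogous ester O1–C7a=C7–C6(=O)–C5H2OMe; it is prepared as the Z isomer and reaches the reactive geometry, C6 cis to C3a, in the flask. Because C5 is the only enolisable carbon of that unit, soft enolisation joins C5 to C4, and loss of water gives the 5-methoxy dienone ring (C3a–C4–C5–C6–C7–C7a) in one operation. The three stereocentres are set earlier, by catalytic asymmetric syn-crotylation (C2, C3) and face-selective allylation of a formyl lactone (C3a).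

Key step: step 9

Assumption: (R)-TRIP, i.e. (R)-3,3′-bis(2,4,6-triisopropylphenyl)-1,1′-binaphthyl-2,2′-diyl hydrogen phosphate, is taken to direct the crotyl group to the Re face of the aryl aldehyde, as it does with aryl aldehydes in general; if the sense proves opposite, the (S)-acid is used.

Step 1
Reactants: 1 3,4,5-trimethoxybenzaldehyde; 2 (Z)-2-(but-2-en-1-yl)-4,4,5,5-tetramethyl-1,3,2-dioxaborolane
Product: 3 (1R,2S)-2-methyl-1-(3,4,5-trimethoxyphenyl)but-3-en-1-ol
Conditions: (R)-TRIP (5 mol%), PhMe, −30 °C; aq. NaHCO3 work-up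
Reagents that add atoms: none
Why: Brønsted-acid-catalysed allylboration through a closed chair transition state should turn the Z geometry of 2 into the syn relation while the chiral phosphoric acid, bound to the boronate, exposes the Re face of the aldehyde, which sets C2 (R) and C3 (S) of the target, cis on the future ring.

Step 2
Reactants: 3 (1R,2S)-2-methyl-1-(3,4,5-trimethoxyphenyl)but-3-en-1-ol
Product: 5 (1R,2S)-2-methyl-1-(3,4,5-trimethoxyphenyl)butane-1,4-diol, via alkylborane 4 (not isolated)
Conditions: 9-BBN (2.2 equiv), THF, 0 °C → rt; then aq. NaOH, H2O2, 0 °C → rt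
Reagents that add atoms: hydrogen peroxide, OO
Why: Anti-Markovnikov hydroboration of the terminal alkene and oxidation of the C–B bond with retention should give the primary alcohol without forming or touching a stereocentre.

Step 3
Reactants: 5 (1R,2S)-2-methyl-1-(3,4,5-trimethoxyphenyl)butane-1,4-diol
Product: 6 (4S,5R)-4-methyl-5-(3,4,5-trimethoxyphenyl)dihydrofuran-2(3H)-one
Conditions: TEMPO (0.2 equiv), PhI(OAc)2 (2.5 equiv), CH2Cl2, rt
Reagents that add atoms: none
Why: In this oxidative lactonisation of a 1,4-diol the oxoammonium salt derived from TEMPO should oxidise the primary alcohol first, the hydroxy aldehyde closes to a lactol, and a second oxidation gives the γ-lactone with the cis 4-methyl/5-aryl pattern intact.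

Step 4
Reactants: 6 (4S,5R)-4-methyl-5-(3,4,5-trimethoxyphenyl)dihydrofuran-2(3H)-one; 7 ethyl formate
Product: 8 (4S,5R)-3-(hydroxymethylene)-4-methyl-5-(3,4,5-trimethoxyphenyl)dihydrofuran-2(3H)-one
Conditions: NaH (1.2 equiv), THF, 0 °C → rt; aq. HCl to pH 3
Reagents that add atoms: none
Why: The crossed Claisen condensation of the lactone enolate with the non-enolisable formate is driven by the stabilised sodium enolate of the 1,3-dicarbonyl product, protonated on work-up, and the non-acidic C4 and C5 centres stay as set.

Step 5
Reactants: 8 (4S,5R)-3-(hydroxymethylene)-4-methyl-5-(3,4,5-trimethoxyphenyl)dihydrofuran-2(3H)-one; 9 allyl methyl carbonate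
Product: 10 (3S,4S,5R)-3-allyl-4-methyl-2-oxo-5-(3,4,5-trimethoxyphenyl)tetrahydrofuran-3-carbaldehyde
Conditions: Pd(PPh3)4 (3 mol%), THF, rt
Reagents that add atoms: none
Why: In this Tsuji–Trost allylation the methoxide released when zerovalent palladium ionises 9 deprotonates the acidic enol, and the planar enolate should be C-allylated by the π-allylpalladium cation on the ring face opposite the cis methyl and aryl groups, setting the quaternary centre with allyl trans to methyl (any O-allyl ether re-ionises under the catalyst).

Step 6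
Reactants: 10 (3S,4S,5R)-3-allyl-4-methyl-2-oxo-5-(3,4,5-trimethoxyphenyl)tetrahydrofuran-3-carbaldehyde
Product: 11 (3S,4S,5R)-3-allyl-3-(dimethoxymethyl)-4-methyl-5-(3,4,5-trimethoxyphenyl)dihydrofuran-2(3H)-one
Conditions: MeOSiMe3 (3 equiv), Me3SiOTf (5 mol%), CH2Cl2, −78 °C; pyridine quench
Reagents that add atoms: methoxytrimethylsilane, CO[Si](C)(C)C
Why: Silyl-triflate-catalysed acetalisation with a silyl methyl ether runs at low temperature without free alcohol or alkoxide, so the non-enolisable formyl group, which an alkoxide could cleave by retro-Claisen attack, is masked before the organolithium step.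

Step 7
Reactants: 11 (3S,4S,5R)-3-allyl-3-(dimethoxymethyl)-4-methyl-5-(3,4,5-trimethoxyphenyl)dihydrofuran-2(3H)-one; 12 3-methoxyprop-1-yne
Product: 14 (5S,6S,7R)-5-allyl-5-(dimethoxymethyl)-7-hydroxy-1-methoxy-6-methyl-7-(3,4,5-trimethoxyphenyl)hept-2-yn-4-one, via lithium acetylide 13 (not isolated)
Conditions: n-BuLi, THF, −78 °C; then 11, −78 → −40 °C; AcOH quench at −78 °C
Reagents that add atoms: none
Why: A lithium acetylide should add only once to the lactone because the tetrahedral lithium alkoxide persists at low temperature until the acidic quench, which joins C7a to the C7–C6–C5 chain with the methoxy group already on C5 and leaves no regiochemical question.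

Step 8
Reactants: 14 (5S,6S,7R)-5-allyl-5-(dimethoxymethyl)-7-hydroxy-1-methoxy-6-methyl-7-(3,4,5-trimethoxyphenyl)hept-2-yn-4-one
Product: 17 (2Z,3R,4S,5R)-3-allyl-2-(3-methoxy-2-oxopropylidene)-4-methyl-5-(3,4,5-trimethoxyphenyl)tetrahydrofuran-3-carbaldehyde, via enaminone 15 (not isolated), via diketone 16 (not isolated)
Conditions: Et2NH, EtOH, rt; concentrate; then 5% aq. oxalic acid–THF (1:2), rt, until the acetal is consumed
Reagents that add atoms: water, O
Why: Conjugate addition of the secondary amine to the ynone and acid hydrolysis of the enaminone is the standard hydration of an ynone to a 1,3-diketone and places the new carbonyl on C6, after which the benzylic hydroxyl closes onto the C7a carbonyl (5-exo-trig), the lactol, with C3a quaternary, loses water toward C7 only, the dimethyl acetal is hydrolysed in the same medium, and the reversibly C7-protonated enol ether should settle as the Z isomer, which keeps the acyl group away from the quaternary centre (any E isomer is carried along, since step 9 interconverts the two).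

Step 9
Reactants: 17 (2Z,3R,4S,5R)-3-allyl-2-(3-methoxy-2-oxopropylidene)-4-methyl-5-(3,4,5-trimethoxyphenyl)tetrahydrofuran-3-carbaldehyde
Product: 21 (2R,3S,3aS)-3a-allyl-5-methoxy-3-methyl-2-(3,4,5-trimethoxyphenyl)-3,3a-dihydrobenzofuran-6(2H)-one, via E isomer 18 (not isolated), via aldol 19 (not isolated), via mesylate 20 (not isolated)
Conditions: MgBr2·OEt2 (2.5 equiv), i-Pr2NEt (5 equiv), CH2Cl2 (0.01 M), 0 °C → rt; then MsCl (2 equiv), 0 °C; then DBU, rt (no heating)
Reagents that add atoms: none
Why: The Z isomer 17 cannot reach C4, but magnesium bromide bound at the C6 carbonyl raises the oxocarbenium–enolate character of the push–pull alkene, so rotation about C7=C7a (helped by reversible bromide addition at C7a) should feed the strained E isomer 18, in which the same Lewis acid chelates the C6 carbonyl and the C5 methoxy oxygen and lets the amine remove a C5 proton, the only one available since C7 is vinylic and C3a quaternary. The magnesium enolate adds to the neopentyl aldehyde C4 to give aldol 19, whose mesylate 20 undergoes E1cB elimination with DBU to install the C4=C5 enol ether of 21. The closest known chemistry is the magnesium halide–amine direct aldol addition of ketones, together with the α′-enolisation of vinylogous esters used in Stork–Danheiser sequences. The six-membered ring closes in a 6-(enolendo)-exo-trig mode, because both enolate carbons C5 and C6 lie inside the new ring while the aldehyde C=O is exocyclic to it. No stereocentre is created, since those formed at C4 and C5 in 19 vanish on elimination and C2, C3 and C3a are not touched. The step needs chemoselectivity, secured by the absence of any nucleophile that could cleave the C4 formyl group by retro-Claisen attack, and it needs the E geometry, supplied under Curtin–Hammett control because only 18 is drained by ring closure; the elimination is run without heating so that the 3a-allyl dienone is not exposed to sigmatropic rearrangement.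

**Compound list**

1 | 3,4,5-trimethoxybenzaldehyde | COc1cc(C=O)cc(OC)c1OC | starting material
2 | (Z)-2-(but-2-en-1-yl)-4,4,5,5-tetramethyl-1,3,2-dioxaborolane | C/C=C\CB1OC(C)(C)C(C)(C)O1 | starting material
3 | (1R,2S)-2-methyl-1-(3,4,5-trimethoxyphenyl)but-3-en-1-ol | O[C@@H](c1cc(OC)c(OC)c(OC)c1)[C@@H](C)C=C | intermediate
4 | (1R,2S)-4-(9-borabicyclo[3.3.1]nonan-9-yl)-2-methyl-1-(3,4,5-trimethoxyphenyl)butan-1-ol (formed in the flask; drawn with the free hydroxyl) | O[C@@H](c1cc(OC)c(OC)c(OC)c1)[C@@H](C)CCB1C2CCCC1CCC2 | intermediate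
5 | (1R,2S)-2-methyl-1-(3,4,5-trimethoxyphenyl)butane-1,4-diol | O[C@@H](c1cc(OC)c(OC)c(OC)c1)[C@@H](C)CCO | intermediate
6 | (4S,5R)-4-methyl-5-(3,4,5-trimethoxyphenyl)dihydrofuran-2(3H)-one | O=C1O[C@@H](c2cc(OC)c(OC)c(OC)c2)[C@@H](C)C1 | intermediate
7 | ethyl formate | CCOC=O | starting material
8 | (4S,5R)-3-(hydroxymethylene)-4-methyl-5-(3,4,5-trimethoxyphenyl)dihydrofuran-2(3H)-one (enol geometry not fixed; tautomer of the 3-formyl lactone) | O=C1O[C@@H](c2cc(OC)c(OC)c(OC)c2)[C@@H](C)C1=CO | intermediate
9 | allyl methyl carbonate | C=CCOC(=O)OC | starting material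
10 | (3S,4S,5R)-3-allyl-4-methyl-2-oxo-5-(3,4,5-trimethoxyphenyl)tetrahydrofuran-3-carbaldehyde | C=CC[C@]1(C=O)C(=O)O[C@@H](c2cc(OC)c(OC)c(OC)c2)[C@H]1C | intermediate
11 | (3S,4S,5R)-3-allyl-3-(dimethoxymethyl)-4-methyl-5-(3,4,5-trimethoxyphenyl)dihydrofuran-2(3H)-one | C=CC[C@]1(C(OC)OC)C(=O)O[C@@H](c2cc(OC)c(OC)c(OC)c2)[C@H]1C | intermediate
12 | 3-methoxyprop-1-yne | C#CCOC | starting material
13 | (3-methoxyprop-1-yn-1-yl)lithium (formed in the flask) | [Li]C#CCOC | intermediate
14 | (5S,6S,7R)-5-allyl-5-(dimethoxymethyl)-7-hydroxy-1-methoxy-6-methyl-7-(3,4,5-trimethoxyphenyl)hept-2-yn-4-one | C=CC[C@]([C@H](C)[C@@H](O)c1cc(OC)c(OC)c(OC)c1)(C(OC)OC)C(=O)C#CCOC | intermediate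
15 | (2E,5S,6S,7R)-5-allyl-2-(diethylamino)-5-(dimethoxymethyl)-7-hydroxy-1-methoxy-6-methyl-7-(3,4,5-trimethoxyphenyl)hept-2-en-4-one (formed in the flask) | C=CC[C@]([C@H](C)[C@@H](O)c1cc(OC)c(OC)c(OC)c1)(C(OC)OC)C(=O)/C=C(/N(CC)CC)COC | intermediate
16 | (5S,6S,7R)-5-allyl-5-(dimethoxymethyl)-7-hydroxy-1-methoxy-6-methyl-7-(3,4,5-trimethoxyphenyl)heptane-2,4-dione (formed in the flask) | C=CC[C@]([C@H](C)[C@@H](O)c1cc(OC)c(OC)c(OC)c1)(C(OC)OC)C(=O)CC(=O)COC | intermediate
17 | (2Z,3R,4S,5R)-3-allyl-2-(3-methoxy-2-oxopropylidene)-4-methyl-5-(3,4,5-trimethoxyphenyl)tetrahydrofuran-3-carbaldehyde | C=CC[C@]1(C=O)/C(=C/C(=O)COC)O[C@@H](c2cc(OC)c(OC)c(OC)c2)[C@H]1C | intermediate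
18 | (2E,3R,4S,5R)-3-allyl-2-(3-methoxy-2-oxopropylidene)-4-methyl-5-(3,4,5-trimethoxyphenyl)tetrahydrofuran-3-carbaldehyde (formed in the flask; the geometry that closes) | C=CC[C@]1(C=O)/C(=C\C(=O)COC)O[C@@H](c2cc(OC)c(OC)c(OC)c2)[C@H]1C | intermediate
19 | (2R,3S,3aS)-3a-allyl-4-hydroxy-5-methoxy-3-methyl-2-(3,4,5-trimethoxyphenyl)-3,3a,4,5-tetrahydrobenzofuran-6(2H)-one (C4 and C5 not defined; formed in the flask) | C=CC[C@]12C(O)C(OC)C(=O)C=C1O[C@@H](c1cc(OC)c(OC)c(OC)c1)[C@H]2C | intermediate
20 | 4-methanesulfonate of 19 (C4 and C5 not defined; formed in the flask) | C=CC[C@]12C(OS(C)(=O)=O)C(OC)C(=O)C=C1O[C@@H](c1cc(OC)c(OC)c(OC)c1)[C@H]2C | intermediate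
21 | (2R,3S,3aS)-3a-allyl-5-methoxy-3-methyl-2-(3,4,5-trimethoxyphenyl)-3,3a-dihydrobenzofuran-6(2H)-one | C=CC[C@]12C=C(OC)C(=O)C=C1O[C@@H](c1cc(OC)c(OC)c(OC)c1)[C@H]2C | target

**Total step count:** 9. **Longest linear sequence:** 9 steps (from 1).

**Steps most likely to fail**

Step 9. Rotation about the exocyclic C7=C7a alkene may be too slow under the magnesium conditions, so that the geometry unable to reach C4 persists and intermolecular aldol addition or loss of the formyl group takes over. Fallback: isomerisation and C–C bond formation are decoupled. From 17, irradiation (365 nm, thioxanthone as triplet sensitiser, THF) should enrich the twisted E isomer 18, which accepts triplet energy less readily. The mixture is then enolised kinetically with Bu2BOTf and i-Pr2NEt in CH2Cl2 at −78 °C, where only 18 can close in a boron-mediated aldol addition. A buffered methanol work-up should give aldol 19 and return unreacted 17, which is irradiated again. The fallback comes back to the route at 19, which is mesylated and eliminated as in step 9. No new compound arises.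

Step 8. Three acid-driven events share one medium, so ionisation at the electron-rich benzylic C–O bond (loss of configuration at C2) or incomplete unmasking of the neopentyl acetal may occur. Fallback: the events are staged. From 14, diethylamine addition gives enaminone 15, which is isolated. Buffered hydrolysis and cyclisation (AcOH/NaOAc, aq. THF, rt) should give the vinylogous ester still carrying the acetal, (Z)-1-[(3R,4S,5R)-3-allyl-3-(dimethoxymethyl)-4-methyl-5-(3,4,5-trimethoxyphenyl)dihydrofuran-2(3H)-ylidene]-3-methoxypropan-2-one F1. The acetal is then cleaved under non-acidic conditions through its collidinium salt (Et3SiOTf, 2,4,6-collidine, CH2Cl2, 0 °C; then H2O), which returns to the route at 17.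

Step 7. Addition to the neopentyl lactone carbonyl may be sluggish, or the tetrahedral adduct may collapse early and take up a second acetylide. Fallback: the three-carbon unit is built by C-acylation instead. From 11, MeLi (1.1 equiv, THF, −78 °C; AcOH quench), the smallest carbon nucleophile, should give the methyl lactol (3S,4S,5R)-3-allyl-3-(dimethoxymethyl)-2,4-dimethyl-5-(3,4,5-trimethoxyphenyl)tetrahydrofuran-2-ol F2. Its open methyl ketone form can enolise only at the methyl group and is acylated under soft enolisation (MgBr2·OEt2, i-Pr2NEt, 1-(methoxyacetyl)-1H-benzotriazole, CH2Cl2, rt). This gives diketone 16, where the fallback comes back to the route; the aqueous oxalic acid stage of step 8 then closes and unmasks it to 17.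

**Further compounds**

F0 | step 9 | none | none
F1 | step 8 | (Z)-1-[(3R,4S,5R)-3-allyl-3-(dimethoxymethyl)-4-methyl-5-(3,4,5-trimethoxyphenyl)dihydrofuran-2(3H)-ylidene]-3-methoxypropan-2-one | C=CC[C@]1(C(OC)OC)/C(=C/C(=O)COC)O[C@@H](c2cc(OC)c(OC)c(OC)c2)[C@H]1C
F2 | step 7 | (3S,4S,5R)-3-allyl-3-(dimethoxymethyl)-2,4-dimethyl-5-(3,4,5-trimethoxyphenyl)tetrahydrofuran-2-ol (mixture at C2) | C=CC[C@]1(C(OC)OC)C(C)(O)O[C@@H](c2cc(OC)c(OC)c(OC)c2)[C@H]1C
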